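**Retrosynthetic overview**

1. Target 15 comes from equatorial methyl addition to the C8 ketone 13 (sets C8), then loss of the silyl group.
2. Key disconnection C11–C12: the zinc homoenolate of the C8 ketone (C11 nucleophilic) is allylated by (2E,6E)-farnesyl chloride under CoBr2 catalysis without allylic transposition.
3. The homoenolate comes from iodomethyl ketone 10, from siloxycyclopropane 9, from the enol ether 8 that Me2CuLi addition to octalone 7 leaves behind (sets C10, then C9).
4. Octalone 7 comes from CBS reduction (sets C3), Birch reduction and asymmetric olefin isomerization (sets C5) of the tetralone 3, made from 6-methoxy-2-tetralone 1.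
5. Ring order: ring A is carried intact from the tetralone; ring B is the anisole ring, made alicyclic by the Birch reduction; no ring-closing C–C step is needed.

Assumption: the SMILES is read as (3S,5S,8R,9R,10S), a cis-fused decalin with H-5, the C10 methyl, the C3 hydroxyl, the C8 methyl and the C9 side chain on one face (β) and the C8 hydroxyl on the other (α); locants C1–C12 in the text are terpenoid locants (C3 carbinol, C4 gem-dimethyl, C5/C10 ring fusion, C8 tertiary carbinol, C9 side-chain carbon, C11/C12 first chain carbons), while the names are systematic.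

**Route**

Step 1
Reactants: 1 6-methoxy-3,4-dihydronaphthalen-2(1H)-one
Product: 3 6-methoxy-1,1-dimethyl-3,4-dihydronaphthalen-2(1H)-one, via monomethyl tetralone 2 (not isolated)
Conditions: NaH (2.3 equiv), MeI (2.6 equiv), THF, 0 °C to rt
Reagents that add atoms: iodomethane, CI
Why: Double enolate C-alkylation at the benzylic α-carbon, which is the most acidic position and is re-enolised after the first methylation; no stereocenter is formed.

Step 2
Reactants: 3 6-methoxy-1,1-dimethyl-3,4-dihydronaphthalen-2(1H)-one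
Product: 4 (2S)-6-methoxy-1,1-dimethyl-1,2,3,4-tetrahydronaphthalen-2-ol
Conditions: (R)-1-methyl-3,3-diphenyltetrahydro-1H,3H-pyrrolo[1,2-c][1,3,2]oxazaborole (10 mol%), BH3·SMe2, THF, −20 °C; aqueous work-up
Reagents that add atoms: none
Why: Corey–Bakshi–Shibata reduction, in which the quaternary benzylic carbon is the large group and the CH2 the small one, so the (R)-catalyst gives the (S)-carbinol that becomes C3 and fixes the absolute configuration of the whole route.

Step 3
Reactants: 4 (2S)-6-methoxy-1,1-dimethyl-1,2,3,4-tetrahydronaphthalen-2-ol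
Product: 6 (6S)-6-hydroxy-5,5-dimethyl-3,4,5,6,7,8-hexahydronaphthalen-2(1H)-one, via dihydroanisole alcohol 5 (not isolated)
Conditions: Li, NH3(l)/THF/t-BuOH, −78 to −33 °C; NH4Cl; then oxalic acid (cat.), MeOH/H2O, rt
Reagents that add atoms: water, O
Why: Birch reduction of the anisole ring (the alkoxide is inert) gives the 1-methoxy-1,4-diene, and mild enol-ether hydrolysis gives the non-conjugated β,γ-enone with the tetrasubstituted ring-fusion alkene left in place; C3 is untouched.

Step 4
Reactants: 6 (6S)-6-hydroxy-5,5-dimethyl-3,4,5,6,7,8-hexahydronaphthalen-2(1H)-one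
Product: 7 (4aS,6S)-6-hydroxy-5,5-dimethyl-4,4a,5,6,7,8-hexahydronaphthalen-2(3H)-one
Conditions: 9-amino-9-deoxy-epi-quinine (20 mol%), CF3CO2H (40 mol%), toluene, 25 °C
Reagents that add atoms: none
Why: Organocatalytic asymmetric olefin isomerization (β,γ to α,β) through a dienamine that is protonated at C4a (C5) on one face by the catalyst, giving H-5 cis to the C3 hydroxyl under catalyst control (the quinidine-derived pseudo-enantiomer is used if it proves to be the matched one); because C3 is already fixed, any minor product is a separable diastereomer and not an enantiomer.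

Step 5
Reactants: 7 (4aS,6S)-6-hydroxy-5,5-dimethyl-4,4a,5,6,7,8-hexahydronaphthalen-2(3H)-one
Product: 8 (2S,4aS,8aS)-1,1,4a-trimethyl-2,6-bis(triethylsilyloxy)-1,2,3,4,4a,7,8,8a-octahydronaphthalene
Conditions: Me2CuLi (3 equiv, from MeLi and CuI), Et3SiCl (4 equiv), Et3N, THF, −78 to −20 °C
Reagents that add atoms: lithium dimethylcuprate, [Li+].C[Cu-]C; chlorotriethylsilane, CC[Si](Cl)(CC)CC
Why: Cuprate conjugate addition to the octalone puts the methyl on C10 cis to H-5 (the usual cis-fused outcome, reinforced here because the trans pathway would be 1,3-diaxial to a C4 methyl), and silyl trapping gives the C8–C9 enol ether regiospecifically while also protecting the C3 oxygen.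

Step 6
Reactants: 8 (2S,4aS,8aS)-1,1,4a-trimethyl-2,6-bis(triethylsilyloxy)-1,2,3,4,4a,7,8,8a-octahydronaphthalene
Product: 9 (1aS,3aS,5S,7aS,7bR)-4,4,7a-trimethyl-1a,5-bis(triethylsilyloxy)decahydro-1H-cyclopropa[a]naphthalene
Conditions: Et2Zn, CH2I2, CH2Cl2, 0 °C to rt
Reagents that add atoms: diiodomethane, ICI
Why: Simmons–Smith cyclopropanation (Furukawa variant) of the electron-rich silyl enol ether from the convex β-face, anti to the pseudo-axial C1 methylene on C10, so that C11 is bonded to C9 cis to the angular methyl and C9 is set.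

Step 7
Reactants: 9 (1aS,3aS,5S,7aS,7bR)-4,4,7a-trimethyl-1a,5-bis(triethylsilyloxy)decahydro-1H-cyclopropa[a]naphthalene
Product: 10 (1R,4aS,6S,8aS)-1-(iodomethyl)-5,5,8a-trimethyl-6-(triethylsilyloxy)octahydronaphthalen-2(1H)-one
Conditions: N-iodosuccinimide (1.1 equiv), CH2Cl2, −20 to 0 °C, dark
Reagents that add atoms: N-iodosuccinimide, O=C1CCC(=O)N1I
Why: Electrophilic (halogenative) ring opening of the siloxycyclopropane, in which iodine attacks the CH2 carbon and the C8–C11 bond breaks with oxocarbenium assistance to give the 2-(iodomethyl) ketone; the C9–C11 bond and the C9 configuration are retained and the secondary silyl ether survives.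

Step 8
Reactants: 10 (1R,4aS,6S,8aS)-1-(iodomethyl)-5,5,8a-trimethyl-6-(triethylsilyloxy)octahydronaphthalen-2(1H)-one; 11 (2E,6E)-1-chloro-3,7,11-trimethyldodeca-2,6,10-triene
Product: 13 (1R,4aS,6S,8aS)-5,5,8a-trimethyl-6-(triethylsilyloxy)-1-[(3E,7E)-4,8,12-trimethyltrideca-3,7,11-trien-1-yl]octahydronaphthalen-2(1H)-one, via alkylzinc iodide 12 (not isolated)
Conditions: Zn dust (BrCH2CH2Br, Me3SiCl activation), LiCl, THF, 25 °C; then CoBr2 (10 mol%), 11 (1.2 equiv), THF/NMP, −10 °C
Reagents that add atoms: none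
Why: Proposed new method: zinc inserts into the primary C–I bond to give the β-zincio ketone (a ketone homoenolate, so C11, the β-carbon of a carbonyl, is now nucleophilic), and CoBr2-catalysed allylation by the allylic chloride forms C11–C12 at the chloride-bearing carbon without allylic transposition or E/Z loss, thus joining two carbons that are both electrophilic in their parent functional groups; the closest known reaction types are the cobalt-catalysed SN2-selective, geometry-retaining allylation of alkylzinc reagents by geranyl- or neryl-type chlorides and the copper-mediated (SN2') allylation of cyclopropanol-derived zinc homoenolates; no stereocenter is formed and C9 is not epimerised because the medium is never basic.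

Step 9
Reactants: 13 (1R,4aS,6S,8aS)-5,5,8a-trimethyl-6-(triethylsilyloxy)-1-[(3E,7E)-4,8,12-trimethyltrideca-3,7,11-trien-1-yl]octahydronaphthalen-2(1H)-one
Product: 15 (2S,4aS,5R,6R,8aS)-1,1,4a,6-tetramethyl-5-[(3E,7E)-4,8,12-trimethyltrideca-3,7,11-trien-1-yl]decahydronaphthalene-2,6-diol, via triethylsilyl ether 14 (not isolated)
Conditions: MeLi (3 equiv), CeCl3 (3.5 equiv), THF, −78 °C; NH4Cl; then Bu4NF, THF, 40 °C
Reagents that add atoms: methyllithium, [Li]C
Why: Organocerium 1,2-addition (non-basic, so no enolisation or epimerisation at C9) from the equatorial β-direction, because the axial α-approach is blocked by the syn-axial C1 methylene on C10, giving the C8 methyl β and the hydroxyl α; fluoride then cleaves the C3 silyl ether.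

**Compound list**

1 | 6-methoxy-3,4-dihydronaphthalen-2(1H)-one (6-methoxy-2-tetralone) | COc1ccc2c(c1)CCC(=O)C2 | starting material
2 | 6-methoxy-1-methyl-3,4-dihydronaphthalen-2(1H)-one (racemic) | COc1ccc2c(c1)CCC(=O)C2C | intermediate
3 | 6-methoxy-1,1-dimethyl-3,4-dihydronaphthalen-2(1H)-one | COc1ccc2c(c1)CCC(=O)C2(C)C | intermediate
4 | (2S)-6-methoxy-1,1-dimethyl-1,2,3,4-tetrahydronaphthalen-2-ol | COc1ccc2c(c1)CC[C@H](O)C2(C)C | intermediate
5 | (2S)-6-methoxy-1,1-dimethyl-1,2,3,4,5,8-hexahydronaphthalen-2-ol | COC1=CCC2=C(C1)CC[C@H](O)C2(C)C | intermediate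
6 | (6S)-6-hydroxy-5,5-dimethyl-3,4,5,6,7,8-hexahydronaphthalen-2(1H)-one | O=C1CCC2=C(C1)CC[C@H](O)C2(C)C | intermediate
7 | (4aS,6S)-6-hydroxy-5,5-dimethyl-4,4a,5,6,7,8-hexahydronaphthalen-2(3H)-one | O=C1C=C2CC[C@H](O)C(C)(C)[C@H]2CC1 | intermediate
8 | (2S,4aS,8aS)-1,1,4a-trimethyl-2,6-bis(triethylsilyloxy)-1,2,3,4,4a,7,8,8a-octahydronaphthalene | CC[Si](CC)(CC)OC1=C[C@@]2(C)CC[C@H](O[Si](CC)(CC)CC)C(C)(C)[C@H]2CC1 | intermediate
9 | (1aS,3aS,5S,7aS,7bR)-4,4,7a-trimethyl-1a,5-bis(triethylsilyloxy)decahydro-1H-cyclopropa[a]naphthalene | C1[C@@H]2[C@@]3(C)CC[C@H](O[Si](CC)(CC)CC)C(C)(C)[C@H]3CC[C@]12O[Si](CC)(CC)CC | intermediate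
10 | (1R,4aS,6S,8aS)-1-(iodomethyl)-5,5,8a-trimethyl-6-(triethylsilyloxy)octahydronaphthalen-2(1H)-one | IC[C@@H]1[C@@]2(C)CC[C@H](O[Si](CC)(CC)CC)C(C)(C)[C@H]2CCC1=O | intermediate
11 | (2E,6E)-1-chloro-3,7,11-trimethyldodeca-2,6,10-triene (farnesyl chloride) | CC(C)=CCC/C(C)=C/CC/C(C)=C/CCl | starting material
12 | {[(1R,4aS,6S,8aS)-5,5,8a-trimethyl-2-oxo-6-(triethylsilyloxy)decahydronaphthalen-1-yl]methyl}zinc iodide | I[Zn]C[C@@H]1[C@@]2(C)CC[C@H](O[Si](CC)(CC)CC)C(C)(C)[C@H]2CCC1=O | intermediate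
13 | (1R,4aS,6S,8aS)-5,5,8a-trimethyl-6-(triethylsilyloxy)-1-[(3E,7E)-4,8,12-trimethyltrideca-3,7,11-trien-1-yl]octahydronaphthalen-2(1H)-one | CC(C)=CCC/C(C)=C/CC/C(C)=C/CC[C@@H]1[C@@]2(C)CC[C@H](O[Si](CC)(CC)CC)C(C)(C)[C@H]2CCC1=O | intermediate
14 | (1R,2R,4aS,6S,8aS)-2,5,5,8a-tetramethyl-6-(triethylsilyloxy)-1-[(3E,7E)-4,8,12-trimethyltrideca-3,7,11-trien-1-yl]decahydronaphthalen-2-ol | CC(C)=CCC/C(C)=C/CC/C(C)=C/CC[C@@H]1[C@@]2(C)CC[C@H](O[Si](CC)(CC)CC)C(C)(C)[C@H]2CC[C@@]1(C)O | intermediate
15 | (2S,4aS,5R,6R,8aS)-1,1,4a,6-tetramethyl-5-[(3E,7E)-4,8,12-trimethyltrideca-3,7,11-trien-1-yl]decahydronaphthalene-2,6-diol | CC(C)=CCC/C(C)=C/CC/C(C)=C/CC[C@@H]1[C@@]2(C)CC[C@H](O)C(C)(C)[C@H]2CC[C@@]1(C)O | target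

**Step count and risks**

Total steps: 9. Longest linear sequence: 9 (from 1; 11 is bought).

Most likely to fail, in this order:

Step 8 (homoenolate allylation). The zinc homoenolate may close back to the zinc cyclopropoxide and stay unreactive, or the cobalt system may fail on this hindered, ketone-bearing alkylzinc. The fallback sets out from 8 and uses a sulfone-stabilised carbanion in place of the homoenolate. The enol ether 8 is alkylated at C9 from the same β-face by PhSCH2Cl and ZnBr2 to give (1R,4aS,6S,8aS)-5,5,8a-trimethyl-1-[(phenylsulfanyl)methyl]-6-(triethylsilyloxy)octahydronaphthalen-2(1H)-one F2. MeLi/CeCl3 then gives the tertiary carbinol (1R,2R,4aS,6S,8aS)-2,5,5,8a-tetramethyl-1-[(phenylsulfanyl)methyl]-6-(triethylsilyloxy)decahydronaphthalen-2-ol F3. Oxidation at sulfur (H2O2, (NH4)6Mo7O24) gives the sulfone (1R,2R,4aS,6S,8aS)-1-[(benzenesulfonyl)methyl]-2,5,5,8a-tetramethyl-6-(triethylsilyloxy)decahydronaphthalen-2-ol F4. Its dianion (n-BuLi, 2.2 equiv) is alkylated by 11 in a plain SN2 reaction to give the alkylated sulfone (1R,2R,4aS,6S,8aS)-1-[(3E,7E)-1-(benzenesulfonyl)-4,8,12-trimethyltrideca-3,7,11-trien-1-yl]-2,5,5,8a-tetramethyl-6-(triethylsilyloxy)decahydronaphthalen-2-ol F5. Reductive desulfonylation (Mg, MeOH) brings the material back to the route at 14.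

Step 4 (C5 set against a small thermodynamic bias, on a tetrasubstituted alkene outside the usual substrate range of this isomerization). The fallback sets out from 6 and gives up kinetic control. DBU in toluene at 60 °C equilibrates 6 to a mixture of 7 and its ring-fusion epimer (4aR,6S)-6-hydroxy-5,5-dimethyl-4,4a,5,6,7,8-hexahydronaphthalen-2(3H)-one F1. The two diastereomers are separated by chromatography and F1 is put back into the equilibration. Enantiopurity is untouched because C3 comes from the CBS step. The material returns to the route at 7.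

Step 9 (both faces of the C8 ketone are hindered, so the facial ratio may be poor). The fallback sets out from 13 and builds the carbinol in two stages. Me3S(O)I and NaH in DMSO deliver CH2 equatorially (reversible betaine formation, thermodynamic control) to give the spiro-epoxide (1R,2R,4aS,6S,8aS)-5,5,8a-trimethyl-6-(triethylsilyloxy)-1-[(3E,7E)-4,8,12-trimethyltrideca-3,7,11-trien-1-yl]octahydro-1H-spiro[naphthalene-2,2'-oxirane] F6, with oxygen axial (α). LiEt3BH opens it at the CH2 carbon to give the C8 methyl carbinol, back on the route at 14.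

**Further compounds**

F1 | step 4 | (4aR,6S)-6-hydroxy-5,5-dimethyl-4,4a,5,6,7,8-hexahydronaphthalen-2(3H)-one | O=C1C=C2CC[C@H](O)C(C)(C)[C@@H]2CC1
F2 | step 8 | (1R,4aS,6S,8aS)-5,5,8a-trimethyl-1-[(phenylsulfanyl)methyl]-6-(triethylsilyloxy)octahydronaphthalen-2(1H)-one | c1ccccc1SC[C@@H]1[C@@]2(C)CC[C@H](O[Si](CC)(CC)CC)C(C)(C)[C@H]2CCC1=O
F3 | step 8 | (1R,2R,4aS,6S,8aS)-2,5,5,8a-tetramethyl-1-[(phenylsulfanyl)methyl]-6-(triethylsilyloxy)decahydronaphthalen-2-ol | c1ccccc1SC[C@@H]1[C@@]2(C)CC[C@H](O[Si](CC)(CC)CC)C(C)(C)[C@H]2CC[C@@]1(C)O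
F4 | step 8 | (1R,2R,4aS,6S,8aS)-1-[(benzenesulfonyl)methyl]-2,5,5,8a-tetramethyl-6-(triethylsilyloxy)decahydronaphthalen-2-ol | O=S(=O)(c1ccccc1)C[C@@H]1[C@@]2(C)CC[C@H](O[Si](CC)(CC)CC)C(C)(C)[C@H]2CC[C@@]1(C)O
F5 | step 8 | (1R,2R,4aS,6S,8aS)-1-[(3E,7E)-1-(benzenesulfonyl)-4,8,12-trimethyltrideca-3,7,11-trien-1-yl]-2,5,5,8a-tetramethyl-6-(triethylsilyloxy)decahydronaphthalen-2-ol (both epimers at the sulfonyl carbon) | CC(C)=CCC/C(C)=C/CC/C(C)=C/CC([C@@H]1[C@@]2(C)CC[C@H](O[Si](CC)(CC)CC)C(C)(C)[C@H]2CC[C@@]1(C)O)S(=O)(=O)c1ccccc1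
F6 | step 9 | (1R,2R,4aS,6S,8aS)-5,5,8a-trimethyl-6-(triethylsilyloxy)-1-[(3E,7E)-4,8,12-trimethyltrideca-3,7,11-trien-1-yl]octahydro-1H-spiro[naphthalene-2,2'-oxirane] | CC(C)=CCC/C(C)=C/CC/C(C)=C/CC[C@@H]1[C@@]2(C)CC[C@H](O[Si](CC)(CC)CC)C(C)(C)[C@H]2CC[C@]13CO3
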